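Benzofuran numbering is used (O1, C2, C3, C3a, C4 to C7, C7a). The retrosynthesis cuts O1–C7a and C2–C3 of the dihydrofuran ring in one stroke, then the C5–acetyl and C5–Br bonds, and splits the side-chain reagent into angelic acid and methacrolein.
Enabling feature: C2 and C3 are vicinal oxygen-bearing carbons, that is, the carbonyl carbons of methacrolein and of an aryl aldehyde. Their polarity is alike, so methacrolein is reversed into a γ-acyloxyallyl metal. C7a of the benzene ring lies para to the C5 acetyl group, so a fluorine there yields to O1. The ester oxygen on C3 is 1,2 to O1, so the angelate can first mask O1 and then migrate to its final place.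
Forward: the benzene ring is bought and dressed at C5 (Br, then acetyl). The reagent is made from angelic acid and methacrolein. The dihydrofuran ring arises last by a formal (3+2) annulation (C3–C3a–C7a plus C2–O1), and no protecting group is used.
Stereochemistry: C3 (R) comes from the aldehyde face chosen by a chiral Cr(salen)Cl catalyst. C2 (R) comes from the syn topicity of the same C–C bond formation, since the syn (1R,2R) adduct maps onto the cis (2R,3R) ring. The Z alkene is bought with angelic acid and never touched.

Key step: step 4

Assumption: compounds 1, 3, 6 and 7 are taken as commercial. The (S,S) ligand is written for attack on the Si face of aldehyde 5, and its antipode is taken instead if a pilot run shows the opposite sense of induction.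

Step 1
Reactants: 1 2-fluoro-3,4-dimethoxybenzaldehyde
Product: 2 5-bromo-2-fluoro-3,4-dimethoxybenzaldehyde
Conditions: Br2 (1.05 equiv), AcOH, rt
Reagents that add atoms: bromine, BrBr
Why: Electrophilic aromatic bromination should go to C5, which is ortho to the 4-methoxy group, para to fluorine and meta to the formyl group, whereas C6 is ortho to the formyl group, meta to fluorine and served only by the 3-methoxy group that its two ortho neighbours twist out of conjugation.

Step 2
Reactants: 2 5-bromo-2-fluoro-3,4-dimethoxybenzaldehyde; 3 tributyl(1-ethoxyvinyl)stannane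
Product: 5 5-acetyl-2-fluoro-3,4-dimethoxybenzaldehyde, via ethoxyvinyl arene 4 (not isolated)
Conditions: PdCl2(PPh3)2 (5 mol %), toluene, 100 °C; then 1 M HCl, THF, rt
Reagents that add atoms: water, O
Why: The Stille coupling of an aryl bromide with the α-ethoxyvinyl stannane (an acetyl anion equivalent) tolerates the formyl group and the C–F bond, and mild acid hydrolysis of enol ether 4 releases the methyl ketone.

Step 3
Reactants: 6 angelic acid; 7 methacrolein
Product: 10 3-chloro-2-methylprop-1-en-1-yl angelate (E/Z mixture at the enol ester bond), via potassium angelate 8 (not isolated), via angeloyl chloride 9 (not isolated)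
Conditions: KOH (1.0 equiv), MeOH, evaporate to dryness; (COCl)2 (1.0 equiv), Et2O, 0 °C; then 7, ZnCl2 (5 mol %), CH2Cl2, −10 °C to rt
Reagents that add atoms: potassium hydroxide, [K+].[OH-] (potassium is held only by 8); oxalyl chloride, O=C(Cl)C(=O)Cl
Why: Oxalyl chloride on the dry potassium salt is the acid-free way to angeloyl chloride that conserves the Z geometry, and the ZnCl2-catalysed addition of an acyl halide to an enal (1,2-addition, then allylic halide shift) is the known route to 3-halopropenyl esters, whose enol ester geometry does not matter because step 4 is stereoconvergent.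

Step 4
Reactants: 5 5-acetyl-2-fluoro-3,4-dimethoxybenzaldehyde; 10 3-chloro-2-methylprop-1-en-1-yl angelate
Product: 13 (2R,3R)-5-acetyl-6,7-dimethoxy-2-(prop-1-en-2-yl)-2,3-dihydro-1-benzofuran-3-yl (2Z)-2-methylbut-2-enoate (target), via silyl ether 11 (not isolated), via caesium alkoxide 12 (not isolated)
Conditions: CrCl3 (10 mol %), Mn powder (3 equiv), (S,S)-N,N'-bis(3,5-di-tert-butylsalicylidene)cyclohexane-1,2-diamine (12 mol %), Et3N (20 mol %), Me3SiCl (1.5 equiv), MeCN, rt; then cannula filtration from Mn into CsF (6 equiv), DMF, 0 °C to rt, no work-up in between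
Reagents that add atoms: chlorotrimethylsilane, C[Si](C)(C)Cl (its silyl group is held only by 11); caesium fluoride, [Cs+].[F-] (its cation is held only by 12)
Why: Proposed new method: Mn holds the CrCl3/salen catalyst at the divalent stage, two single-electron transfers convert allylic chloride 10 into a γ-(angeloyloxy)allyl complex of trivalent chromium (methacrolein with its carbonyl carbon turned nucleophilic), this attacks the formyl carbon of 5 through its oxygen-bearing carbon (C2–C3 bond) and Me3SiCl releases the catalyst as silyl ether 11; CsF then bares the C3 oxygen, the angeloyl group moves from O1 to that oxygen through a five-membered 2-oxido-1,3-dioxolane, and alkoxide 12 displaces fluoride at C7a by addition–elimination (O1–C7a bond). The closest known reaction types are the catalytic enantioselective Nozaki–Hiyama addition of 3-chloropropenyl esters to aldehydes with a Cr(salen)Cl catalyst, the base-induced 1,2-acyl shift of diol monoesters and the fluoride-promoted SNAr of silyl ethers on activated aryl fluorides, and only their union into one formal (3+2) annulation is new. The dihydrofuran ring closes by 5-exo-trig attack of O1 on C7a (the C7a=C7 bond taken as acceptor) through a Meisenheimer anion whose charge rests on the para acetyl group at C5. C3 (R) is controlled by the aldehyde face that the chiral salen complex leaves open, and C2 (R) by the syn topicity that allyl transfer from this catalyst type shows whatever the E/Z ratio of the halide, the syn adduct being the one that maps onto the cis ring. The step needs aldehyde over ketone selectivity (inherent to allylchromium reagents), attack through the substituted allyl terminus (chromium rests on the primary carbon) and ring closure by O1 alone (the C3 oxygen could only form a four-membered ring, so the reversible acyl shift is drained by the irreversible SNAr).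

Compound list
1 | 2-fluoro-3,4-dimethoxybenzaldehyde | O=Cc1ccc(OC)c(OC)c1F | starting material
2 | 5-bromo-2-fluoro-3,4-dimethoxybenzaldehyde | O=Cc1cc(Br)c(OC)c(OC)c1F | intermediate
3 | tributyl(1-ethoxyvinyl)stannane | C=C(OCC)[Sn](CCCC)(CCCC)CCCC | starting material
4 | 5-(1-ethoxyvinyl)-2-fluoro-3,4-dimethoxybenzaldehyde | C=C(OCC)c1cc(C=O)c(F)c(OC)c1OC | intermediate
5 | 5-acetyl-2-fluoro-3,4-dimethoxybenzaldehyde | CC(=O)c1cc(C=O)c(F)c(OC)c1OC | intermediate
6 | angelic acid, (2Z)-2-methylbut-2-enoic acid | C/C=C(/C)C(=O)O | starting material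
7 | methacrolein, 2-methylprop-2-enal | C=C(C)C=O | starting material
8 | potassium angelate | C/C=C(/C)C(=O)[O-].[K+] | intermediate
9 | angeloyl chloride, (2Z)-2-methylbut-2-enoyl chloride | C/C=C(/C)C(=O)Cl | intermediate
10 | 3-chloro-2-methylprop-1-en-1-yl (2Z)-2-methylbut-2-enoate, E/Z mixture at the enol ester bond | ClCC(C)=COC(=O)/C(C)=C\C | intermediate
11 | (1R,2R)-1-(5-acetyl-2-fluoro-3,4-dimethoxyphenyl)-3-methyl-1-(trimethylsilyloxy)but-3-en-2-yl (2Z)-2-methylbut-2-enoate | C=C(C)[C@@H](OC(=O)/C(C)=C\C)[C@H](O[Si](C)(C)C)c1cc(C(C)=O)c(OC)c(OC)c1F | intermediate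
12 | caesium (1R,2R)-1-(5-acetyl-2-fluoro-3,4-dimethoxyphenyl)-1-[(2Z)-2-methylbut-2-enoyloxy]-3-methylbut-3-en-2-olate | C=C(C)[C@@H]([O-])[C@H](OC(=O)/C(C)=C\C)c1cc(C(C)=O)c(OC)c(OC)c1F.[Cs+] | intermediate
13 | (2R,3R)-5-acetyl-6,7-dimethoxy-2-(prop-1-en-2-yl)-2,3-dihydro-1-benzofuran-3-yl (2Z)-2-methylbut-2-enoate | C=C(C)[C@H]1Oc2c(cc(C(C)=O)c(OC)c2OC)[C@H]1OC(=O)/C(C)=C\C | target

Total step count: 4. Longest linear sequence: 3 steps (1 to 2 to 5 to 13).

Steps most likely to fail

Step 4 (labelled step). Several processes could go wrong:
- poor facial or syn/anti selectivity of the allyl transfer with the 2-methyl-substituted donor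
- reductive pinacol dimerisation of the electron-poor aldehyde
- intermolecular acyl transfer to the free alkoxide before ring closure
- base-induced loss of the ester with aromatisation of the five-membered ring

The fallback is stepwise, uses known reaction types, sets out from 5 and comes back at 13. 2-Methylprop-2-en-1-ol is protected (MOMCl, i-Pr2NEt, CH2Cl2) as 3-(methoxymethoxy)-2-methylprop-1-ene F1. This is lithiated next to oxygen (s-BuLi, THF, −78 °C) and trapped with 2-isopropoxy-4,4,5,5-tetramethyl-1,3,2-dioxaborolane to give the (Z)-γ-alkoxyallyl pinacol boronate F2. Chiral phosphoric acid catalysed allylboration of 5 with (S)-3,3'-bis(2,4,6-triisopropylphenyl)-1,1'-binaphthyl-2,2'-diyl hydrogen phosphate (5 mol %, toluene, −30 °C) runs through a closed chair and touches only the aldehyde. It should give the syn (1R,2R) methoxymethyl ether alcohol F3. HCl in MeOH removes the acetal to give the syn diol F4. Cs2CO3 in DMF closes the ring by SNAr to the cis alcohol F5. Finally F5 is esterified in toluene at 80 °C, without nucleophilic catalyst, with angelic 2,4,6-trichlorobenzoic anhydride F6 (from 6, 2,4,6-trichlorobenzoyl chloride and Et3N) to give 13.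

Step 3. The acyl unit may isomerise from Z to E at the acyl chloride stage or under ZnCl2, and the enal may polymerise. The fallback sets out from 7 and comes back at 13, and it brings the angelate in last. Acetyl chloride adds to 7 (ZnCl2 cat., CH2Cl2, 0 °C) to give 3-chloro-2-methylprop-1-en-1-yl acetate F7. Under the conditions of step 4 this should carry 5 through the acetoxy silyl ether F8 to the cis acetate F9, with the acetyl group now serving as the migrating mask. K2CO3 in MeOH at 0 °C frees the cis alcohol F5. F5 is then esterified with the mixed anhydride F6 as above, under conditions known to conserve the Z geometry, to give 13.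

Step 1. Bromination may compete at C6 (para to the 3-methoxy group), or a second bromination may occur. The fallback sets out from 1, comes back at 5 and replaces steps 1 and 2 by one directed metalation. 1-Methylpiperazine and n-BuLi give lithium 4-methylpiperazin-1-ide F10. This adds to the formyl group of 1 and masks it in the flask as the lithium α-amino alkoxide F11. n-BuLi (THF, −40 °C) then metalates ortho to the 4-methoxy group to give the C5-lithio species F12. N-Methoxy-N-methylacetamide followed by aqueous acid delivers both carbonyl groups of 5.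

Further compounds
F1 | step 4 | 3-(methoxymethoxy)-2-methylprop-1-ene | C=C(C)COCOC
F2 | step 4 | 2-[(2Z)-3-(methoxymethoxy)-2-methylprop-2-en-1-yl]-4,4,5,5-tetramethyl-1,3,2-dioxaborolane | COCO/C=C(/C)CB1OC(C)(C)C(C)(C)O1
F3 | step 4 | (1R,2R)-1-(5-acetyl-2-fluoro-3,4-dimethoxyphenyl)-2-(methoxymethoxy)-3-methylbut-3-en-1-ol | C=C(C)[C@@H](OCOC)[C@H](O)c1cc(C(C)=O)c(OC)c(OC)c1F
F4 | step 4 | (1R,2R)-1-(5-acetyl-2-fluoro-3,4-dimethoxyphenyl)-3-methylbut-3-ene-1,2-diol | C=C(C)[C@@H](O)[C@H](O)c1cc(C(C)=O)c(OC)c(OC)c1F
F5 | step 4 | 1-[(2R,3R)-3-hydroxy-6,7-dimethoxy-2-(prop-1-en-2-yl)-2,3-dihydro-1-benzofuran-5-yl]ethanone | C=C(C)[C@H]1Oc2c(cc(C(C)=O)c(OC)c2OC)[C@H]1O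
F6 | step 4 | angelic 2,4,6-trichlorobenzoic anhydride | C/C=C(/C)C(=O)OC(=O)c1c(Cl)cc(Cl)cc1Cl
F7 | step 3 | 3-chloro-2-methylprop-1-en-1-yl acetate, E/Z mixture | ClCC(C)=COC(C)=O
F8 | step 3 | (1R,2R)-1-(5-acetyl-2-fluoro-3,4-dimethoxyphenyl)-3-methyl-1-(trimethylsilyloxy)but-3-en-2-yl acetate | C=C(C)[C@@H](OC(C)=O)[C@H](O[Si](C)(C)C)c1cc(C(C)=O)c(OC)c(OC)c1F
F9 | step 3 | (2R,3R)-5-acetyl-6,7-dimethoxy-2-(prop-1-en-2-yl)-2,3-dihydro-1-benzofuran-3-yl acetate | C=C(C)[C@H]1Oc2c(cc(C(C)=O)c(OC)c2OC)[C@H]1OC(C)=O
F10 | step 1 | lithium 4-methylpiperazin-1-ide | CN1CC[N-]CC1.[Li+]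
F11 | step 1 | lithium (2-fluoro-3,4-dimethoxyphenyl)(4-methylpiperazin-1-yl)methanolate | COc1ccc(C([O-])N2CCN(C)CC2)c(F)c1OC.[Li+]
F12 | step 1 | lithium (2-fluoro-5-lithio-3,4-dimethoxyphenyl)(4-methylpiperazin-1-yl)methanolate | COc1c([Li])cc(C([O-])N2CCN(C)CC2)c(F)c1OC.[Li+]
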